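The amounts of target in the winter, dusk and noon runs climb, peak and fade at different charges, so you need a number that carries from one flask to the next.

| flask | substrate | partner | remark | time |
|---|---|---|---|---|
| winter | 0.050 M | 2.5 equiv | run made earlier |  |
| dusk | 0.075 M | 2.5 equiv | run made earlier |  |
| noon | 0.10 M | 1.2 equiv | run made earlier |  |
| flask | 0.10 M | 2.50 equiv |  | 10 h |

| winter: time / h | winter: target / % | dusk: time / h | dusk: target / % | noon: time / h | noon: target / % |
|---|---|---|---|---|---|
| 0.100 | 9.8 | 0.100 | 13.5 | 0.100 | 9.7 |
| 0.250 | 16.4 | 0.250 | 17.7 | 0.250 | 14.4 |
| 0.833 | 19.5 | 0.833 | 18.2 | 0.833 | 16.9 |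
| 2.50 | 10.9 | 2.50 | 11.4 | 2.50 | 10.8 |
| 8.00 | 3.0 | 8.00 | 1.4 | 8.00 | 1.7 |

(readings scatter by 0.5 percentage points)



- time, not beyond 10 h, at which the flask holds most target
- the amount of target, in percent of the substrate charged, at that time
- the first time at which target reaches 6.3%, in the same percent, in min

That number is s, the target formed per substrate consumed, and two separate sets of readings can give it. Averaged over the runs, target falls from 11.0% at 2.50 h to 2.03% at 8.00 h, which, if the fall is exponential, is a decay constant d of 0.307 h⁻¹, and running that decay back to the start gives 23.8%. The early readings average 11.0% at 0.100 h and 16.2% at 0.250 h, and if you replace the rise by the saturating curve s·t/(t+τ), with τ the time to half the plateau, those averages give 23.5%. The means agree, but run by run the early way wanders from 21.3% in noon to 29.8% in winter, and it rests on a small difference between close readings, so I carry the late figure: s = 23.8%, target formed per substrate consumed, the selectivity of the route.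

The forecast for the flask is a peak at 0.4 h (0.28 h to 0.62 h) holding 19% (17% to 21.5%), with 6.3% reached after 2.1 min (1.5 min to 3.2 min), on the view that “about 21–25% of substrate ever becomes target”. My own reckoning differs: s decayed by d over the forecast's peak time gives 21.0%, higher than the forecast's peak, though it ignores substrate still unconverted then.

The flask peaks at 0.378 h with 20.9%, and reaches 6.3% after 1.59 min, sooner than the forecast.

    substrate + partner ⇌ target (K = 28.0 M⁻¹, k = 0.196 M⁻¹ min⁻¹)
    substrate + partner → isomer of the product (k = 0.619 M⁻¹ min⁻¹)

The reaction to the isomer of the product is the largest single effect on this peak: the flask without it would reach 82.4% instead of 20.9%. At 0.378 h the flask has 4.82% of its substrate left, and s of what has gone is 22.7%, against the 20.9% it holds. In the neighbour flask with 0.620 equiv of partner, the limiting reagent, each partner takes one substrate, so s times that charge gives about 14.8% of the substrate charged; the computed best is 10.9%, and 0.33% of the partner charge remains at 10.0 h.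

The runs were generated by integration for an exercise, and the scatter is random.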